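(All runs are calculated with made-up constants; the scatter is artificial.)

Grey and amber differ in J, and at the second reading the amber run holds 0.509 of the grey run's L, against a ratio of J charges of 0.507. The blue run holds 0.499 of it, against a ratio of [G][J] charges of 0.520. So we read the early rate as first order in G and first order in J, and we call rate/([G][J]) the grip.

| flask | G | J | X | time |
|---|---|---|---|---|
| grey | 250 mM | 750 mM | 1.30 mM |  |
| blue | 150 mM | 650 mM | 1.30 mM |  |
| amber | 250 mM | 380 mM | 1.30 mM |  |
| green | 250 mM | 750 mM | 1.30 mM | 320 min |

| run | time / min | [L] / mM |
|---|---|---|
| grey run | 2.9 | 14.5 |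
| grey run | 8.7 | 40.7 |
| grey run | 17 | 69.7 |
| grey run | 26 | 97.3 |
| grey run | 38 | 121.9 |
| grey run | 50 | 140.1 |
| grey run | 65 | 153.0 |
| grey run | 80 | 163.3 |
| blue run | 2.9 | 8.2 |
| blue run | 8.7 | 20.3 |
| blue run | 17 | 36.2 |
| blue run | 26 | 46.7 |
| blue run | 38 | 62.1 |
| blue run | 50 | 73.7 |
| blue run | 65 | 78.4 |
| blue run | 80 | 87.5 |
| amber run | 2.9 | 6.0 |
| amber run | 8.7 | 20.7 |
| amber run | 17 | 37.5 |
| amber run | 26 | 51.4 |
| amber run | 38 | 64.2 |
| amber run | 50 | 74.4 |
| amber run | 65 | 86.9 |
| amber run | 80 | 92.2 |

(each reading ± 1 mM)

* order of the initial rate in [J], near the charge of the grey run, the rate being that where two percent of its G are L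
* order of the initial rate in [G], near the charge of the grey run, the rate being that where two percent of its G are L (one fixed amount of L, the same in the runs compared)
* the blue run starts with 100 mM less of G and of J than the grey run, and with no L. Compared where both hold the same amount of G, once fifteen percent of what the blue run was charged with has turned into L, is the blue run faster, slower or alike (within a tenth)?
* L in the green run at 320 min, as a share of the G charged

- Overall: G + J -> L, with X as catalyst.
- Constant volume, constant temperature.
- "The second partner" is J.
- An order is taken over about fifteen percent of the charge, up and down.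

Over the first 8.7 min the grey run's grip reads 0.0279 M⁻¹ min⁻¹. The bench rule: the grey charge holds J at 3.00 times G, so treat [J] as constant (pseudo-first-order). Then G has a fixed half-life of 33.1 min, and the green run's 320 min holds 9.67 of them.

The border shows in the grey run. Between 50 min and 80 min its grip reads 0.0131 M⁻¹ min⁻¹, about half of the early value. The blue run over those minutes reads 0.0116 M⁻¹ min⁻¹, with about half the L. So the grip follows the clock.

We carry the fade half-life, the time in which the grip halves: 80.6 min as a lifetime, so 55.8 min. A fading grip sums to its start value held for one lifetime, and 320 min collects nearly all of that sum. With [J] taken at 625 mM, the green run's G gets 1.38 lifetimes, which gives us 74.8%.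

For the same-G question, the grey and blue runs reach that point near 38 min and 8.7 min. That gap of 29.3 min is about half a fade half-life, so we expect the blue run faster, by a factor of 1.44.

The forecast says 1, 0.95, faster and 79%, a share higher than ours: “So the loss follows time, not product”.

The flask gives 1.0, 1.0, faster and 75.0%.

    X + G + J → L + X (20.70 M⁻² min⁻¹)
    J → Qi (0.01620 min⁻¹)
    G + J + L → 2 L (0.1248 M⁻² min⁻¹)

The green run's 320 min is 5.73 fade half-lives. The passing of J into Qi is the main reason for its shortfall: with that step taken away, the green run reaches >99.9%. At the point compared, the blue run, younger by 0.525 of a fade half-life, stands at 1.2 of the grey rate, less than our 1.44, and with the step taken away that ratio is 0.70.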